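**Plan**

Retrosynthesis: the C2 hydroxyl and the C2'=C3' olefin of the target are first tied back into an iodo-oxolane (O–C3' and C2'–I, both temporary). The racemic hemiketal behind it is cut at C2–OH (enolate oxygenation), C2–C1' (enolate alkylation), C8'–C9' (alkenylzinc plus enal) and O1–C2 (phenoxide displacement).
Forward: ring B (O1, C2, C3, C3a, C7a) is closed first on the acetophenone. The side chain is grown on geranyl acetate (C8' oxidation, C8'–C9' bond, dienone), joined to C2 as its allylic bromide, and C2 is then hydroxylated.
Enabling feature: the hemiketal OH on C2 of ring B is homoallylic to C2'=C3', the only olefin not conjugated to a carbonyl, and C2 inverts through the ring-opened 1-aryl-1,2-dione. An oxolane bond from that oxygen to C3' can therefore capture one enantiomer.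
Stereochemistry: 2'E comes from geranyl acetate, 6'E from the allylic oxidation, 9'E from syn hydrozirconation. (R)-C2 is selected by a chiral phosphoric acid during the iodoetherification, and zinc then reopens the temporary ring without touching C2.

Key step: step 11

Assumption: the C2 hemiketal interconverts with its mirror image only under acid or base catalysis and should hold its configuration through a cold, neutral work-up. The sense of induction of the chiral acid cannot be predicted, so the enantiomer of the acid that leads to 20 is assigned by a first run.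
Locants: benzofuranone O1 to C7a, side chain C1' to C12'. In spiro compound 20 the oxolane positions 3', 4', 5' are side-chain C1', C2', C3'. The spiro carbon of 20 has the same spatial arrangement as (R)-C2 of the target; its descriptor reads S only because the iodine-bearing oxolane oxygen outranks O1.

**Route**

Step 1
Reactants: 1 2'-hydroxy-6'-methylacetophenone
Product: 2 2-bromo-1-(2-hydroxy-6-methylphenyl)ethan-1-one
Conditions: CuBr2 (2 equiv), EtOAc/CHCl3, reflux
Reagents that add atoms: copper dibromide, Br[Cu]Br
Why: Copper dibromide brominates the enolisable methyl ketone selectively at the α-carbon (α-halogenation of a ketone through its copper-bound enol), and the hydrogen-bonded phenol ring should be left alone under these heterogeneous conditions.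

Step 2
Reactants: 2 2-bromo-1-(2-hydroxy-6-methylphenyl)ethan-1-one
Product: 3 4-methyl-1-benzofuran-3(2H)-one
Conditions: NaOAc, EtOH, reflux, argon
Reagents that add atoms: none
Why: The phenoxide formed by the mild base displaces the primary α-keto bromide in a 5-exo-tet intramolecular Williamson etherification that closes ring B.

Step 3
Reactants: 4 2-methylbut-3-yn-2-ol
Product: 5 trimethyl[(2-methylbut-3-yn-2-yl)oxy]silane
Conditions: Me3SiCl, Et3N, 4-(dimethylamino)pyridine (cat.), CH2Cl2, 0 °C to rt
Reagents that add atoms: chlorotrimethylsilane, C[Si](C)(C)Cl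
Why: Silyl ether protection removes the acidic O–H that would consume the zirconium hydride and the organozinc in step 5, and the trimethylsilyl group is chosen because it should fall off together with the acetate in step 7.

Step 4
Reactants: 6 geranyl acetate
Product: 8 (2E,6E)-3,7-dimethyl-8-oxoocta-2,6-dien-1-yl acetate, via 8-hydroxygeranyl acetate 7 (not isolated)
Conditions: SeO2 (cat.), t-BuOOH, salicylic acid (cat.), CH2Cl2, rt; then crude, MnO2, CH2Cl2, rt
Reagents that add atoms: selenium dioxide, O=[Se]=O; tert-butyl hydroperoxide, CC(C)(C)OO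
Why: Riley allylic oxidation (ene reaction then [2,3]-sigmatropic shift) attacks the E-methyl of the more electron-rich 6,7-olefin to give the E-allylic alcohol, the 2,3-olefin being deactivated by the allylic acetate, and MnO2 then brings the crude alcohol (and any material already over-oxidised) to the single enal.

Step 5
Reactants: 5 trimethyl[(2-methylbut-3-yn-2-yl)oxy]silane; 8 (2E,6E)-3,7-dimethyl-8-oxoocta-2,6-dien-1-yl acetate
Product: 11 rac-(2E,6E,9E)-8-hydroxy-3,7,11-trimethyl-11-(trimethylsilyloxy)dodeca-2,6,9-trien-1-yl acetate, via alkenylzirconocene chloride 9 (not isolated), via alkenyl(methyl)zinc 10 (not isolated)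
Conditions: 5, Cp2Zr(H)Cl, CH2Cl2, rt; Me2Zn, toluene, −65 °C; then 8, 0 °C; aq. NaHCO3
Reagents that add atoms: none
Why: Syn hydrozirconation of the terminal alkyne puts zirconium on the terminal carbon and fixes the 9E geometry, zirconium-to-zinc transmetalation gives an alkenylzinc that adds 1,2 to the enal while tolerating the acetate (alkenylzinc addition to an aldehyde), and the new carbinol centre is formed racemic because step 6 erases it.

Step 6
Reactants: 11 rac-(2E,6E,9E)-8-hydroxy-3,7,11-trimethyl-11-(trimethylsilyloxy)dodeca-2,6,9-trien-1-yl acetate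
Product: 12 (2E,6E,9E)-3,7,11-trimethyl-8-oxo-11-(trimethylsilyloxy)dodeca-2,6,9-trien-1-yl acetate
Conditions: MnO2 (excess), CH2Cl2, rt
Reagents that add atoms: none
Why: MnO2 oxidises the doubly allylic secondary alcohol to the cross-conjugated dienone (allylic alcohol oxidation) and should not act on the acetate or the silyl ether.

Step 7
Reactants: 12 (2E,6E,9E)-3,7,11-trimethyl-8-oxo-11-(trimethylsilyloxy)dodeca-2,6,9-trien-1-yl acetate
Product: 13 (3E,6E,10E)-2,12-dihydroxy-2,6,10-trimethyldodeca-3,6,10-trien-5-one
Conditions: K2CO3 (0.3 equiv), MeOH, 0 °C to rt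
Reagents that add atoms: none
Why: Carbonate-catalysed methanolysis (transesterification) removes the acetate and cleaves the trimethylsilyl ether in the same operation, while the low temperature and substoichiometric base are meant to keep methoxide from adding to the α-branched and β-neopentyl enone termini.

Step 8
Reactants: 13 (3E,6E,10E)-2,12-dihydroxy-2,6,10-trimethyldodeca-3,6,10-trien-5-one
Product: 14 (3E,6E,10E)-12-bromo-2-hydroxy-2,6,10-trimethyldodeca-3,6,10-trien-5-one
Conditions: CBr4, PPh3, CH2Cl2, −20 to 0 °C; used at once
Reagents that add atoms: tetrabromomethane, BrC(Br)(Br)Br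
Why: The Appel reaction converts the primary allylic alcohol to the bromide by SN2 displacement of its oxyphosphonium with the 10E olefin intact, the tertiary alcohol being too hindered to be activated under these conditions.

Step 9
Reactants: 3 4-methyl-1-benzofuran-3(2H)-one; 14 (3E,6E,10E)-12-bromo-2-hydroxy-2,6,10-trimethyldodeca-3,6,10-trien-5-one
Product: 16 rac-2-[(2E,6E,9E)-11-hydroxy-3,7,11-trimethyl-8-oxododeca-2,6,9-trien-1-yl]-4-methyl-1-benzofuran-3(2H)-one, via lithium 4-methyl-1-benzofuran-3-olate 15 (not isolated)
Conditions: 3 (2.5 equiv), LiN(SiMe3)2 (2.4 equiv), THF, −78 °C; then 14, −78 to −20 °C; aq. NH4Cl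
Reagents that add atoms: none
Why: SN2 C-alkylation of the aromatic lithium enolate by the primary allylic bromide forms C2–C1' as a racemic centre, the lithium counterion in THF favouring carbon over oxygen attack, the excess enolate suppressing a second alkylation, and both β-positions of the dienone being too hindered to compete as Michael acceptors at low temperature.

Step 10
Reactants: 16 rac-2-[(2E,6E,9E)-11-hydroxy-3,7,11-trimethyl-8-oxododeca-2,6,9-trien-1-yl]-4-methyl-1-benzofuran-3(2H)-one
Product: 19 rac-2-hydroxy-2-[(2E,6E,9E)-11-hydroxy-3,7,11-trimethyl-8-oxododeca-2,6,9-trien-1-yl]-4-methyl-1-benzofuran-3(2H)-one, via lithium enolate 17 (not isolated), via lithium C2-peroxide 18 (not isolated)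
Conditions: LiN(SiMe3)2 (1.1 equiv), THF, −78 °C; O2, P(OEt)3, −78 °C; AcOH, −78 °C to rt
Reagents that add atoms: dioxygen, O=O
Why: The base is funnelled to the far more acidic C2–H, the enolate captures O2 to give the C2 peroxide and triethyl phosphite reduces it in the flask (enolate oxygenation), so that the racemic tertiary hemiketal should be released on cold acidic quench before base can act on the ring-opened dione.

Step 11
Reactants: 19 rac-2-hydroxy-2-[(2E,6E,9E)-11-hydroxy-3,7,11-trimethyl-8-oxododeca-2,6,9-trien-1-yl]-4-methyl-1-benzofuran-3(2H)-one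
Product: 20 (2S,4'S,5'R)-5'-[(3E,6E)-8-hydroxy-4,8-dimethyl-5-oxonona-3,6-dien-1-yl]-4'-iodo-4,5'-dimethyl-3H-spiro[1-benzofuran-2,2'-oxolan]-3-one
Conditions: N-iodosuccinimide (1.2 equiv, in portions), the appropriate enantiomer of 3,3'-bis(2,4,6-triisopropylphenyl)-1,1'-binaphthyl-2,2'-diyl hydrogen phosphate (10 mol%), toluene/CH2Cl2, −30 °C, dark; aq. Na2S2O3
Reagents that add atoms: N-iodosuccinimide, O=C1CCC(=O)N1I
Why: Proposed new method: the phosphoric acid activates N-iodosuccinimide by hydrogen bonding and passes I+ to the isolated side-chain C2'=C3' olefin while its P=O accepts a hydrogen bond from the hemiketal OH, so the iodonium is opened by that oxygen at tertiary C3' anti to iodine, and because the same acid shuttles protons for the ring-chain interconversion of the two hemiketal enantiomers, the faster-cyclising (R) form should be replenished continuously (dynamic kinetic resolution). The closest known reaction types are chiral-phosphoric-acid-catalysed enantioselective haloetherification and halo-spiroketalisation of alkenols, 5-endo iodoetherification of homoallylic alcohols, and acid-catalysed acetalisations run as dynamic kinetic resolutions, and what is new is their combination on a racemising hemiketal. The oxolane closes 5-endo-trig with Markovnikov opening at C3', the 4-exo attack at C2' being disfavoured by ring strain and by the lower cation-stabilising ability of the secondary carbon. The spiro centre is not created but selected from the equilibrating pair by the catalyst and then frozen, since a spiroketal flanked by a carbonyl should not reopen under these conditions, whereas the two new centres (oxolane C5' and C4') follow from stereospecific anti addition across the E olefin (iodine cis to the 5'-methyl) with their absolute sense set by the catalyst-bound iodonium. Site selectivity rests on C2'=C3' being the only olefin not deactivated by conjugation to a carbonyl, and the remote tertiary alcohol cannot reach an iodonium through a ring of reasonable size. Either anti adduct with the (2S) spiro centre reopens to the same target, and an adduct of opposite C2 configuration formed on the catalyst-preferred olefin face is a diastereomer removable on silica, so two selection events guard the enantiopurity.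

Step 12
Reactants: 20 (2S,4'S,5'R)-5'-[(3E,6E)-8-hydroxy-4,8-dimethyl-5-oxonona-3,6-dien-1-yl]-4'-iodo-4,5'-dimethyl-3H-spiro[1-benzofuran-2,2'-oxolan]-3-one
Product: 21 (2R)-2-hydroxy-2-[(2E,6E,9E)-11-hydroxy-3,7,11-trimethyl-8-oxododeca-2,6,9-trien-1-yl]-4-methyl-1-benzofuran-3(2H)-one
Conditions: Zn dust (activated), NH4Cl, EtOH, 0 °C to rt; filtration, pH 7 buffer, cold concentration
Reagents that add atoms: none
Why: In this Boord-type reductive β-elimination zinc inserts into the C4'–I bond and the carbon–zinc bond expels the ketal oxygen from C5', the five-membered ring allowing only the near-anti alignment that returns the E C2'=C3' olefin, while the spiro carbon is not a reacting centre and its oxygen is protonated by NH4Cl to the (R)-hemiketal.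

**Compound list**

1 | 2'-hydroxy-6'-methylacetophenone | CC(=O)c1c(C)cccc1O | starting material
2 | 2-bromo-1-(2-hydroxy-6-methylphenyl)ethan-1-one | Cc1cccc(O)c1C(=O)CBr | intermediate
3 | 4-methyl-1-benzofuran-3(2H)-one | Cc1cccc2OCC(=O)c12 | intermediate
4 | 2-methylbut-3-yn-2-ol | CC(C)(O)C#C | starting material
5 | trimethyl[(2-methylbut-3-yn-2-yl)oxy]silane | C#CC(C)(C)O[Si](C)(C)C | intermediate
6 | geranyl acetate, (2E)-3,7-dimethylocta-2,6-dien-1-yl acetate | CC(=O)OC/C=C(\C)CCC=C(C)C | starting material
7 | 8-hydroxygeranyl acetate, (2E,6E)-8-hydroxy-3,7-dimethylocta-2,6-dien-1-yl acetate | CC(=O)OC/C=C(\C)CC/C=C(\C)CO | intermediate (not isolated)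
8 | (2E,6E)-3,7-dimethyl-8-oxoocta-2,6-dien-1-yl acetate | CC(=O)OC/C=C(\C)CC/C=C(\C)C=O | intermediate
9 | chlorobis(cyclopentadienyl)[(1E)-3-methyl-3-(trimethylsilyloxy)but-1-en-1-yl]zirconium | CC(C)(O[Si](C)(C)C)/C=C/[Zr](Cl)(C1C=CC=C1)C1C=CC=C1 | intermediate (not isolated)
10 | methyl[(1E)-3-methyl-3-(trimethylsilyloxy)but-1-en-1-yl]zinc | CC(C)(O[Si](C)(C)C)/C=C/[Zn]C | intermediate (not isolated)
11 | rac-(2E,6E,9E)-8-hydroxy-3,7,11-trimethyl-11-(trimethylsilyloxy)dodeca-2,6,9-trien-1-yl acetate (racemic at C8) | CC(=O)OC/C=C(\C)CC/C=C(\C)C(O)/C=C/C(C)(C)O[Si](C)(C)C | intermediate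
12 | (2E,6E,9E)-3,7,11-trimethyl-8-oxo-11-(trimethylsilyloxy)dodeca-2,6,9-trien-1-yl acetate | CC(=O)OC/C=C(\C)CC/C=C(\C)C(=O)/C=C/C(C)(C)O[Si](C)(C)C | intermediate
13 | (3E,6E,10E)-2,12-dihydroxy-2,6,10-trimethyldodeca-3,6,10-trien-5-one | OC/C=C(\C)CC/C=C(\C)C(=O)/C=C/C(C)(C)O | intermediate
14 | (3E,6E,10E)-12-bromo-2-hydroxy-2,6,10-trimethyldodeca-3,6,10-trien-5-one | BrC/C=C(\C)CC/C=C(\C)C(=O)/C=C/C(C)(C)O | intermediate
15 | lithium 4-methyl-1-benzofuran-3-olate | [Li+].[O-]c1coc2cccc(C)c12 | intermediate (not isolated)
16 | rac-2-[(2E,6E,9E)-11-hydroxy-3,7,11-trimethyl-8-oxododeca-2,6,9-trien-1-yl]-4-methyl-1-benzofuran-3(2H)-one (racemic at C2) | C/C(=C\CC1Oc2cccc(C)c2C1=O)CC/C=C(\C)C(=O)/C=C/C(C)(C)O | intermediate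
17 | lithium enolate of 16, lithium 2-[(2E,6E,9E)-11-hydroxy-3,7,11-trimethyl-8-oxododeca-2,6,9-trien-1-yl]-4-methyl-1-benzofuran-3-olate | [Li+].[O-]c1c(C/C=C(\C)CC/C=C(\C)C(=O)/C=C/C(C)(C)O)oc2cccc(C)c12 | intermediate (not isolated)
18 | lithium salt of the racemic C2 hydroperoxide of 16 | C/C(=C\CC1(O[O-])Oc2cccc(C)c2C1=O)CC/C=C(\C)C(=O)/C=C/C(C)(C)O.[Li+] | intermediate (not isolated)
19 | rac-2-hydroxy-2-[(2E,6E,9E)-11-hydroxy-3,7,11-trimethyl-8-oxododeca-2,6,9-trien-1-yl]-4-methyl-1-benzofuran-3(2H)-one (racemic target hemiketal) | C/C(=C\CC1(O)Oc2cccc(C)c2C1=O)CC/C=C(\C)C(=O)/C=C/C(C)(C)O | intermediate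
20 | (2S,4'S,5'R)-5'-[(3E,6E)-8-hydroxy-4,8-dimethyl-5-oxonona-3,6-dien-1-yl]-4'-iodo-4,5'-dimethyl-3H-spiro[1-benzofuran-2,2'-oxolan]-3-one (spiro carbon arranged as C2 of the target; iodine cis to the 5'-methyl) | C2[C@@]1(O[C@](C)(CC/C=C(\C)C(=O)/C=C/C(C)(C)O)[C@H]2I)Oc3cccc(C)c3C1=O | intermediate
21 | (2R)-2-hydroxy-2-[(2E,6E,9E)-11-hydroxy-3,7,11-trimethyl-8-oxododeca-2,6,9-trien-1-yl]-4-methyl-1-benzofuran-3(2H)-one | C/C(=C\C[C@@]1(O)Oc2cccc(C)c2C1=O)CC/C=C(\C)C(=O)/C=C/C(C)(C)O | target

**Summary**

Total steps: 12. Longest linear sequence: 9 steps (steps 4 to 12, from geranyl acetate 6 to 21).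

**Steps most likely to fail**

Step 11 is the only step that rests on a reaction type not yet demonstrated. The hemiketal enantiomers may interconvert too slowly for a dynamic process, the catalyst may discriminate them poorly, or N-iodosuccinimide may iodinate the ring-opened phenol. If only the dynamics fail, the reaction is stopped at partial conversion and the recovered hemiketal is racemised with a trace of Et3N and resubmitted. The fallback proper uses known chemistry, sets out from 19 and comes back at 20. Iodoetherification of 19 with N-iodosuccinimide and NaHCO3 in MeCN at 0 °C, without chiral catalyst, is the established 5-endo iodocyclisation of homoallylic alcohols and should give the racemic anti adducts. These are 20 with its mirror image, the (2R,4'R,5'S)-spiro iodide F1, and possibly the second anti pair, the (2S,4'R,5'S)-spiro iodide F2 and the (2R,4'S,5'R)-spiro iodide F3. The two diastereomeric pairs are parted on silica and each is resolved by preparative HPLC on cellulose tris(3,5-dimethylphenylcarbamate), which should be unproblematic because the spiroketals are configurationally fixed. Compound 20 rejoins the route at step 12, F2 reopens to the same target under the step 12 conditions, and F1 and F3 are set aside.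

Step 12 may lose the configuration at C2 if the zinc hemiketal alkoxide freed by the elimination opens to the phenoxide dione before it is protonated, and zinc may also cleave a C2–O bond α to the aryl ketone. The fallback gives up the temporary ring, sets out from 19 and comes back at 21. Racemic 19 is resolved directly by preparative chromatography on amylose tris(3,5-dimethylphenylcarbamate) (hexane/2-propanol, no acidic or basic additive, column kept cold). This should deliver 21 and its mirror image, the (2S)-enantiomer F4, which is racemised with catalytic Et3N in CH2Cl2 and returned to the column as 19.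

Step 9 may lose the bromide to O-alkylation (giving the 3-allyloxybenzofuran), to a second alkylation at C2, or to conjugate addition of the enolate to the dienone. The fallback sets out from 13 and 3 and comes back at 16. The primary hydroxyl of 13 is acylated with 1,1'-carbonyldiimidazole (THF, 0 °C, the tertiary hydroxyl not reacting) to the (2E,6E,9E)-11-hydroxy-3,7,11-trimethyl-8-oxododeca-2,6,9-trien-1-yl imidazole-1-carboxylate F5. Enolate 15 (from 3 and LiN(SiMe3)2, 2 equiv, THF, −78 °C) is C-acylated by F5 to the corresponding allylic 4-methyl-3-oxo-2,3-dihydro-1-benzofuran-2-carboxylate F6. Pd(PPh3)4 (zerovalent palladium, 5 mol%, THF, rt) then effects decarboxylative allylation of the Tsuji–Trost type. The π-allyl palladium species and the enolate arise together, in equal amounts and under neutral conditions, and should recombine at the unsubstituted allyl terminus to give 16 without bromide or strong base at the bond-forming stage.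

Further compounds
F1 | step 11 | (2R,4'R,5'S)-5'-[(3E,6E)-8-hydroxy-4,8-dimethyl-5-oxonona-3,6-dien-1-yl]-4'-iodo-4,5'-dimethyl-3H-spiro[1-benzofuran-2,2'-oxolan]-3-one (mirror image of 20) | C2[C@]1(O[C@@](C)(CC/C=C(\C)C(=O)/C=C/C(C)(C)O)[C@@H]2I)Oc3cccc(C)c3C1=O
F2 | step 11 | (2S,4'R,5'S)-5'-[(3E,6E)-8-hydroxy-4,8-dimethyl-5-oxonona-3,6-dien-1-yl]-4'-iodo-4,5'-dimethyl-3H-spiro[1-benzofuran-2,2'-oxolan]-3-one (second anti adduct, spiro centre as in 20) | C2[C@@]1(O[C@@](C)(CC/C=C(\C)C(=O)/C=C/C(C)(C)O)[C@@H]2I)Oc3cccc(C)c3C1=O
F3 | step 11 | (2R,4'S,5'R)-5'-[(3E,6E)-8-hydroxy-4,8-dimethyl-5-oxonona-3,6-dien-1-yl]-4'-iodo-4,5'-dimethyl-3H-spiro[1-benzofuran-2,2'-oxolan]-3-one (mirror image of F2) | C2[C@]1(O[C@](C)(CC/C=C(\C)C(=O)/C=C/C(C)(C)O)[C@H]2I)Oc3cccc(C)c3C1=O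
F4 | step 12 | (2S)-2-hydroxy-2-[(2E,6E,9E)-11-hydroxy-3,7,11-trimethyl-8-oxododeca-2,6,9-trien-1-yl]-4-methyl-1-benzofuran-3(2H)-one (mirror image of 21) | C/C(=C\C[C@]1(O)Oc2cccc(C)c2C1=O)CC/C=C(\C)C(=O)/C=C/C(C)(C)O
F5 | step 9 | (2E,6E,9E)-11-hydroxy-3,7,11-trimethyl-8-oxododeca-2,6,9-trien-1-yl 1H-imidazole-1-carboxylate | O=C(OC/C=C(\C)CC/C=C(\C)C(=O)/C=C/C(C)(C)O)n1ccnc1
F6 | step 9 | (2E,6E,9E)-11-hydroxy-3,7,11-trimethyl-8-oxododeca-2,6,9-trien-1-yl 4-methyl-3-oxo-2,3-dihydro-1-benzofuran-2-carboxylate (racemic at C2) | Cc1cccc2OC(C(=O)OC/C=C(\C)CC/C=C(\C)C(=O)/C=C/C(C)(C)O)C(=O)c12
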